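**Retrosynthetic overview**

1. Target 22 ⇒ acyclic lactol–allylboronate 20 in the last step. The C6–C7 bond closes the ten-membered carbocycle first (alkene C7=C11 attacks C6 and C13 gives up boron, as the cyclase cation gives up H+). O6 then lactonises onto C12.
2. 19/20 ⇒ ynoate 16 by syn-hydroalumination and borylmethylation. This fixes C8 cis to CO2Me, the geometry a chair transition state needs for the trans-lactone.
3. 16 ⇒ aldehyde 12 + methyl propiolate (C8 set by catalyst control) + (S)-2-methylbutanoic acid. The ester goes on before cyclisation, so no protecting groups are used.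
4. 12 ⇒ aldehyde 5 + allyl ylide 9. The Wittig reaction sets the C1=C10 geometry and ozonolysis of the allyl group reveals C8.
5. 5 ⇒ (S)-cyclohex-3-ene-1-carboxylic acid 1, which holds C1–C6, C15 and the C4 centre. An alkoxy-radical ring scission distinguishes C1 (CHO) from C6 (lactol acetate; the oxolane is a temporary mask, not a target ring).

Assumption: atoms carry germacranolide numbers (C6 lactone carbinol, C7, C8 acyloxy carbon, C1=C10 enoate, C4 bearing C15H2OH, C11–C13 acrylate unit), and the ProPhenol enantiomer in step 7 is the one that delivers the alkyne to the Si face, written here as (S,S).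

**Route**

Step 1
Reactants: 1 (S)-cyclohex-3-ene-1-carboxylic acid
Product: 2 [(1S)-cyclohex-3-en-1-yl]methanol
Conditions: LiAlH4, THF, 0 °C to rt; H2O work-up
Reagents that add atoms: none
Why: LiAlH4 reduction of the carboxylic acid to the primary alcohol; the C4 stereocentre is not touched and the isolated alkene is inert.

Step 2
Reactants: 2 [(1S)-cyclohex-3-en-1-yl]methanol
Product: 4 (1S,4S,5S)-6-oxabicyclo[3.2.1]octan-4-ol, via trans-epoxide 3 (not isolated)
Conditions: mCPBA, CH2Cl2, 0 °C to rt; then CSA (10 mol %), rt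
Reagents that add atoms: mCPBA (3-chloroperbenzoic acid), OOC(=O)c1cccc(Cl)c1
Why: Prilezhaev epoxidation followed by acid-catalysed 5-exo trans-diaxial (Fürst–Plattner) opening by the CH2OH group, which only the anti epoxide 3 can undergo (the syn epoxide, about half of the material, is removed by chromatography); the two new centres are destroyed in step 3, so only the O15–C6 bond and the C1 hydroxyl matter.

Step 3
Reactants: 4 (1S,4S,5S)-6-oxabicyclo[3.2.1]octan-4-ol
Product: 5 (4S)-4-(3-oxopropyl)oxolan-2-yl acetate (anomer mixture)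
Conditions: PhI(OAc)2, I2, CH2Cl2, visible light, rt
Reagents that add atoms: (diacetoxyiodo)benzene, CC(=O)OI(OC(C)=O)c1ccccc1
Why: Suárez hypoiodite β-fragmentation: the C1 alkoxy radical cleaves the C1–C6 bond because that gives the ring-oxygen-stabilised C6 radical, which is oxidised to the oxocarbenium ion and trapped by acetate, so C1 emerges as the free aldehyde and C6 as a lactol acetate; C4 is untouched.

Step 4
Reactants: 6 methyl (triphenyl-λ5-phosphanylidene)acetate; 7 allyl bromide
Product: 9 methyl 2-(triphenyl-λ5-phosphanylidene)pent-4-enoate, via phosphonium bromide 8 (not isolated)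
Conditions: CHCl3, reflux; then 2 M NaOH, CH2Cl2/H2O, 0 °C
Reagents that add atoms: 7 allyl bromide, C=CCBr
Why: C-alkylation of a stabilised phosphorus ylide by a reactive allylic halide, then deprotonation of the phosphonium salt back to the ylide; no stereocentre is formed.

Step 5
Reactants: 5 (4S)-4-(3-oxopropyl)oxolan-2-yl acetate; 9 methyl 2-(triphenyl-λ5-phosphanylidene)pent-4-enoate
Product: 10 methyl (2E)-5-[(3S)-5-acetoxyoxolan-3-yl]-2-(prop-2-en-1-yl)pent-2-enoate (anomer mixture)
Conditions: toluene, 90 °C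
Reagents that add atoms: 9 methyl 2-(triphenyl-λ5-phosphanylidene)pent-4-enoate, COC(=O)C(CC=C)=P(c1ccccc1)(c1ccccc1)c1ccccc1
Why: Wittig olefination with an α-substituted stabilised ylide, which gives the trisubstituted enoate with the new chain trans to CO2Me (the C1=C10 geometry of the target); the neutral conditions leave the lactol acetate alone.

Step 6
Reactants: 10 methyl (2E)-5-[(3S)-5-acetoxyoxolan-3-yl]-2-(prop-2-en-1-yl)pent-2-enoate
Product: 12 methyl (2E)-5-[(3S)-5-acetoxyoxolan-3-yl]-2-(2-oxoethyl)pent-2-enoate (anomer mixture), via ozonide 11 (not isolated)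
Conditions: O3, CH2Cl2, −78 °C, Sudan Red 7B end-point; then PPh3, −78 °C to rt
Reagents that add atoms: ozone, [O-][O+]=O
Why: Chemoselective ozonolysis of the electron-richer monosubstituted alkene (the dye indicator stops the reaction before the conjugated enoate is attacked) and reductive cleavage of the ozonide to the C8 aldehyde, which is used at once because it is a β,γ-unsaturated aldehyde.

Step 7
Reactants: 12 methyl (2E)-5-[(3S)-5-acetoxyoxolan-3-yl]-2-(2-oxoethyl)pent-2-enoate; 13 methyl propiolate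
Product: 14 methyl (4R,6E)-9-[(3S)-5-acetoxyoxolan-3-yl]-4-hydroxy-6-(methoxycarbonyl)non-6-en-2-ynoate (anomer mixture)
Conditions: Me2Zn, (S,S)-ProPhenol (20 mol %), Ph3P=O (40 mol %), toluene, 0–4 °C, slow addition of 12; H2O quench
Reagents that add atoms: 13 methyl propiolate, C#CC(=O)OC
Why: Zinc–ProPhenol catalysed asymmetric alkynylation of an aldehyde, where the chiral dinuclear zinc alkynylide adds to the Si face and sets C8 as R; the amine-free medium limits enolisation and the alcohol is acylated directly before it can lactonise onto C14.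

Step 8
Reactants: 14 methyl (4R,6E)-9-[(3S)-5-acetoxyoxolan-3-yl]-4-hydroxy-6-(methoxycarbonyl)non-6-en-2-ynoate; 15 (2S)-2-methylbutanoic acid
Product: 16 methyl (4R,6E)-9-[(3S)-5-acetoxyoxolan-3-yl]-6-(methoxycarbonyl)-4-{[(2S)-2-methylbutanoyl]oxy}non-6-en-2-ynoate (anomer mixture)
Conditions: DCC, DMAP (10 mol %), CH2Cl2, 0 °C
Reagents that add atoms: 15 (2S)-2-methylbutanoic acid, CC[C@H](C)C(=O)O
Why: Steglich esterification of the propargylic alcohol with retention at C8; the side-chain stereocentre comes from the acid and is not epimerised at 0 °C.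

Step 9
Reactants: 16 methyl (4R,6E)-9-[(3S)-5-acetoxyoxolan-3-yl]-6-(methoxycarbonyl)-4-{[(2S)-2-methylbutanoyl]oxy}non-6-en-2-ynoate; 17 2-(iodomethyl)-4,4,5,5-tetramethyl-1,3,2-dioxaborolane
Product: 19 methyl (2Z,4R,6E)-9-[(3S)-5-acetoxyoxolan-3-yl]-6-(methoxycarbonyl)-4-{[(2S)-2-methylbutanoyl]oxy}-2-[(4,4,5,5-tetramethyl-1,3,2-dioxaborolan-2-yl)methyl]nona-2,6-dienoate (anomer mixture), via vinylalane 18 (not isolated)
Conditions: DIBAL-H, HMPA, THF, 0 °C; then 17, 0 °C to rt; H2O work-up
Reagents that add atoms: 17 2-(iodomethyl)-4,4,5,5-tetramethyl-1,3,2-dioxaborolane, ICB1OC(C)(C)C(C)(C)O1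
Why: Conjugate syn-hydroalumination of the ynoate with the DIBAL-H–HMPA complex (which spares ordinary and olefinic esters) puts H on C7 and Al on C11, and borylmethylation of the α-alumino enoate with retention gives the allylboronate with C8 cis to CO2Me and trans to CH2B.

Step 10
Reactants: 19 methyl (2Z,4R,6E)-9-[(3S)-5-acetoxyoxolan-3-yl]-6-(methoxycarbonyl)-4-{[(2S)-2-methylbutanoyl]oxy}-2-[(4,4,5,5-tetramethyl-1,3,2-dioxaborolan-2-yl)methyl]nona-2,6-dienoate
Product: 22 methyl (3aS,4R,6E,10S,11aR)-10-(hydroxymethyl)-3-methylidene-4-{[(2S)-2-methylbutanoyl]oxy}-2-oxo-2,3,3a,4,5,8,9,10,11,11a-decahydrocyclodeca[b]furan-6-carboxylate, via lactol 20 (not isolated), via boryl ether 21 (not isolated)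
Conditions: 0.1 M HCl, THF/H2O, rt; then toluene (2 mM), BHT, 95 °C; then TsOH (10 mol %), rt
Reagents that add atoms: water, O
Why: Proposed new method: hydrolysis of the lactol acetate gives lactol 20, whose open hydroxy-aldehyde form undergoes a closed six-membered (Hoffmann type I) allylboration in which C8 (trans to CH2B) and the aldehyde chain are both equatorial, giving the 6,7-anti pair; allylic strain with the cis CO2Me holds H8 in the alkene plane, so C6 adds anti to the C8–C9 bond and next to the acyloxy group, giving 6R,7S, and the boryl ether 21 then lactonises onto C12 and frees C15–OH; the closest known chemistry is the tandem allylboration–lactonisation of 2-alkoxycarbonyl allylboronates and the allylation of lactols, neither yet shown for a ten-membered ring.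

**Compound list**

1 | (S)-cyclohex-3-ene-1-carboxylic acid | C1=CC[C@@H](C(=O)O)CC1 | starting material
2 | [(1S)-cyclohex-3-en-1-yl]methanol | C1=CC[C@@H](CO)CC1 | intermediate
3 | [(1R,3S,6S)-7-oxabicyclo[4.1.0]heptan-3-yl]methanol (epoxide anti to CH2OH) | OC[C@H]1CC[C@@H]2O[C@@H]2C1 | intermediate
4 | (1S,4S,5S)-6-oxabicyclo[3.2.1]octan-4-ol | O[C@H]1CC[C@H]2C[C@@H]1OC2 | intermediate
5 | (4S)-4-(3-oxopropyl)oxolan-2-yl acetate (anomer mixture) | O=CCC[C@@H]1COC(OC(C)=O)C1 | intermediate
6 | methyl (triphenyl-λ5-phosphanylidene)acetate | COC(=O)C=P(c1ccccc1)(c1ccccc1)c1ccccc1 | starting material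
7 | allyl bromide | C=CCBr | starting material
8 | (1-methoxy-1-oxopent-4-en-2-yl)triphenylphosphonium bromide | COC(=O)C(CC=C)[P+](c1ccccc1)(c1ccccc1)c1ccccc1.[Br-] | intermediate
9 | methyl 2-(triphenyl-λ5-phosphanylidene)pent-4-enoate | COC(=O)C(CC=C)=P(c1ccccc1)(c1ccccc1)c1ccccc1 | intermediate
10 | methyl (2E)-5-[(3S)-5-acetoxyoxolan-3-yl]-2-(prop-2-en-1-yl)pent-2-enoate (anomer mixture) | COC(=O)/C(CC=C)=C/CC[C@@H]1COC(OC(C)=O)C1 | intermediate
11 | methyl (2E)-5-[(3S)-5-acetoxyoxolan-3-yl]-2-(1,2,4-trioxolan-3-ylmethyl)pent-2-enoate | COC(=O)/C(CC2OCOO2)=C/CC[C@@H]1COC(OC(C)=O)C1 | intermediate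
12 | methyl (2E)-5-[(3S)-5-acetoxyoxolan-3-yl]-2-(2-oxoethyl)pent-2-enoate (anomer mixture) | COC(=O)/C(CC=O)=C/CC[C@@H]1COC(OC(C)=O)C1 | intermediate
13 | methyl propiolate | C#CC(=O)OC | starting material
14 | methyl (4R,6E)-9-[(3S)-5-acetoxyoxolan-3-yl]-4-hydroxy-6-(methoxycarbonyl)non-6-en-2-ynoate (anomer mixture) | COC(=O)C#C[C@H](O)C/C(C(=O)OC)=C\CC[C@@H]1COC(OC(C)=O)C1 | intermediate
15 | (2S)-2-methylbutanoic acid | CC[C@H](C)C(=O)O | starting material
16 | methyl (4R,6E)-9-[(3S)-5-acetoxyoxolan-3-yl]-6-(methoxycarbonyl)-4-{[(2S)-2-methylbutanoyl]oxy}non-6-en-2-ynoate (anomer mixture) | COC(=O)C#C[C@H](OC(=O)[C@@H](C)CC)C/C(C(=O)OC)=C\CC[C@@H]1COC(OC(C)=O)C1 | intermediate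
17 | 2-(iodomethyl)-4,4,5,5-tetramethyl-1,3,2-dioxaborolane | ICB1OC(C)(C)C(C)(C)O1 | starting material
18 | α-(diisobutylalumanyl) enoate from syn-hydroalumination of 16 (Al cis to H7; C8 cis to CO2Me) | COC(=O)/C([Al](CC(C)C)CC(C)C)=C\[C@H](OC(=O)[C@@H](C)CC)C/C(C(=O)OC)=C\CC[C@@H]1COC(OC(C)=O)C1 | intermediate
19 | methyl (2Z,4R,6E)-9-[(3S)-5-acetoxyoxolan-3-yl]-6-(methoxycarbonyl)-4-{[(2S)-2-methylbutanoyl]oxy}-2-[(4,4,5,5-tetramethyl-1,3,2-dioxaborolan-2-yl)methyl]nona-2,6-dienoate (anomer mixture) | COC(=O)/C(CB1OC(C)(C)C(C)(C)O1)=C\[C@H](OC(=O)[C@@H](C)CC)C/C(C(=O)OC)=C\CC[C@@H]1COC(OC(C)=O)C1 | intermediate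
20 | lactol of 19: the 5-hydroxyoxolan-3-yl analogue (anomer mixture; in equilibrium with the C6 aldehyde and free C15–OH) | COC(=O)/C(CB1OC(C)(C)C(C)(C)O1)=C\[C@H](OC(=O)[C@@H](C)CC)C/C(C(=O)OC)=C\CC[C@@H]1COC(O)C1 | intermediate
21 | ten-membered (6R,7S,8R,4S) allylboration product: C6–O–Bpin, C7 bearing the 2-(methoxycarbonyl)vinyl group, free C15–OH | C=C(C(=O)OC)[C@H]1[C@H](OB2OC(C)(C)C(C)(C)O2)C[C@@H](CO)CC/C=C(/C(=O)OC)C[C@H]1OC(=O)[C@@H](C)CC | intermediate
22 | methyl (3aS,4R,6E,10S,11aR)-10-(hydroxymethyl)-3-methylidene-4-{[(2S)-2-methylbutanoyl]oxy}-2-oxo-2,3,3a,4,5,8,9,10,11,11a-decahydrocyclodeca[b]furan-6-carboxylate | C=C1C(=O)O[C@@H]2C[C@@H](CO)CC/C=C(/C(=O)OC)C[C@@H](OC(=O)[C@@H](C)CC)[C@@H]12 | target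

**Step count and risks**

Total step count: 10. Longest linear sequence: 9 steps (steps 1–3 and 5–10); step 4 is a one-step side branch.

The three steps most likely to fail:

Step 10 (ring closure). The lactol holds only a small share of open aldehyde, so the thermal allylboration may be slow and oligomerise. The face of C7 that is attacked rests on an allylic-strain argument that the ten-membered transition state may override; a cyclic transition state with C9 on the same side as C6 would give the 6,7-bis-epimer. The fallback moves the ring closure from boron to indium. It sets out from 16: the same hydroalumination is run but the alane is trapped with formaldehyde to give the hydroxymethyl enoate F1. Appel bromination (CBr4, PPh3) gives the allylic bromide F2, and dilute aqueous acid gives the bromo lactol F3. Indium powder in THF–water at high dilution then closes the ring by a Barbier allylation of the lactol (allylindium reagents add to lactols in water and equilibrate, so the macrocycle rather than the alkene geometry selects the transition state). The indium alkoxide lactonises, and the sequence comes back to the route at 22.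

Step 9 (hydroalumination and borylmethylation). The hydride reagent must pick the ynoate over three other esters and the lactol acetate, the propargylic ester could divert the hydride to an allenoate, and the alane may alkylate sluggishly. The fallback replaces aluminium by tin and palladium. It sets out from 16: Pd(PPh3)4-catalysed syn-hydrostannation with Bu3SnH gives the α-stannyl enoate F4, iodine gives the α-iodo enoate F5 with retention, and Pd-catalysed Suzuki coupling with bis(pinacolboryl)methane and KOH installs the CH2Bpin group. It comes back to the route at 19 with the same alkene geometry.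

Step 7 (asymmetric alkynylation). Aldehyde 12 is β,γ-unsaturated and may isomerise or self-condense under the zinc alkoxides, the new alkoxide can lactonise onto C14, and linear aliphatic aldehydes give the lowest ee in this reaction. The fallback makes the carbinol by reduction instead of addition. It sets out from 12: lithium methyl propiolate at −78 °C gives the epimeric alcohol F6, Dess–Martin periodinane gives the ynone F7, and Noyori transfer hydrogenation with RuCl[(R,R)-TsDPEN](p-cymene) in HCO2H/Et3N sets 8R. It comes back to the route at 14.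

**Further compounds**

F1 | step 10 | methyl (2Z,4R,6E)-9-[(3S)-5-acetoxyoxolan-3-yl]-2-(hydroxymethyl)-6-(methoxycarbonyl)-4-{[(2S)-2-methylbutanoyl]oxy}nona-2,6-dienoate | COC(=O)/C(CO)=C\[C@H](OC(=O)[C@@H](C)CC)C/C(C(=O)OC)=C\CC[C@@H]1COC(OC(C)=O)C1
F2 | step 10 | methyl (2E,4R,6E)-9-[(3S)-5-acetoxyoxolan-3-yl]-2-(bromomethyl)-6-(methoxycarbonyl)-4-{[(2S)-2-methylbutanoyl]oxy}nona-2,6-dienoate (C4 carbon cis to CO2Me) | COC(=O)/C(CBr)=C\[C@H](OC(=O)[C@@H](C)CC)C/C(C(=O)OC)=C\CC[C@@H]1COC(OC(C)=O)C1
F3 | step 10 | lactol of F2: the 5-hydroxyoxolan-3-yl analogue (anomer mixture) | COC(=O)/C(CBr)=C\[C@H](OC(=O)[C@@H](C)CC)C/C(C(=O)OC)=C\CC[C@@H]1COC(O)C1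
F4 | step 9 | methyl (2E,4R,6E)-9-[(3S)-5-acetoxyoxolan-3-yl]-6-(methoxycarbonyl)-4-{[(2S)-2-methylbutanoyl]oxy}-2-(tributylstannyl)nona-2,6-dienoate (Sn cis to H3) | COC(=O)/C([Sn](CCCC)(CCCC)CCCC)=C\[C@H](OC(=O)[C@@H](C)CC)C/C(C(=O)OC)=C\CC[C@@H]1COC(OC(C)=O)C1
F5 | step 9 | methyl (2E,4R,6E)-9-[(3S)-5-acetoxyoxolan-3-yl]-2-iodo-6-(methoxycarbonyl)-4-{[(2S)-2-methylbutanoyl]oxy}nona-2,6-dienoate (I cis to H3) | COC(=O)/C(I)=C\[C@H](OC(=O)[C@@H](C)CC)C/C(C(=O)OC)=C\CC[C@@H]1COC(OC(C)=O)C1
F6 | step 7 | methyl (6E)-9-[(3S)-5-acetoxyoxolan-3-yl]-4-hydroxy-6-(methoxycarbonyl)non-6-en-2-ynoate (both C4 epimers) | COC(=O)C#CC(O)C/C(C(=O)OC)=C\CC[C@@H]1COC(OC(C)=O)C1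
F7 | step 7 | methyl (6E)-9-[(3S)-5-acetoxyoxolan-3-yl]-6-(methoxycarbonyl)-4-oxonon-6-en-2-ynoate | COC(=O)C#CC(=O)C/C(C(=O)OC)=C\CC[C@@H]1COC(OC(C)=O)C1
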